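## The problem

CNP0394509.2 (26) is a germacranolide-type sesquiterpenoid. Its ten-membered carbocycle (C1–C10) is bridged by an oxygen from C4 to C1, which gives a 2,3-dihydrofuran whose C1=C2 bond is an enol ether, and it is fused at C6/C7 to a butenolide whose exocyclic C5=C6 bond lies inside the macrocycle. Numbering used throughout: C1 is the enol-ether carbon, C2 (=CH) and C3 (CH2) the other dihydrofuran carbons, C4 the quaternary carbon carrying the ring oxygen and a methyl group, C5=C6 the ylidene bond (C6 on the lactone oxygen), C7=C11 the butenolide alkene, C8 the methacrylate carbon, C9 a CH2, C10 the tertiary carbinol, C12 the lactone carbonyl and C13 the acetoxymethyl carbon. There are three stereocentres, C4, C8 and C10. C8 and C10 are 1,3-related with their oxygens on the same face, so one can direct the other once both sit in a six-membered ring. C4 is separated from them by sp2 carbons and needs its own source of absolute configuration. The enol ether (acid), the dienyl lactone and the methacrylate (bases, nucleophiles), the allylic acetate and the tertiary alcohol next to the enol ether are fragile and must be revealed late; the tetrasubstituted C7=C11 bond must be built with C12 cis to C6 before the lactone can exist. The enabling feature is that C1 and C6 are both at the ketone oxidation level and stand 1,6 across the carbocycle: the enol ether is the dehydrated hemiketal of a C1 ketone with the C4 hydroxyl, and the ylidene lactone is the enol lactone of a C6 ketone with the C12 acid. A cyclodecane-1,6-dione is what remains when the central alkene of a bicyclo[4.4.0]dec-1(6)-ene (ring A = C1–C6, ring B = C1, C6, C7–C10) is cleaved, so the medium ring need not be closed by a cyclisation.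

## Retrosynthesis

**C8–O acyl bond (26 ⇒ 25 ⇒ 24).** The methacrylate is removed first, because it is a Michael acceptor that would not survive organometallic, oxidative or acidic steps. This leaves alcohol 25 and, one protecting group further back, silyl ether 24. The C8 oxygen is held as a tert-butyldiphenylsilyl ether until the heterocycles exist. The C8 hydroxyl is, like the C4 hydroxyl, γ to the C1 ketone, and an acid-stable silyl group removes it from the competition for C1. The forward steps ask only for a buffered desilylation and acylation of a secondary alcohol beside an unreactive tertiary one.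

**C1–O(C4) and C6–O(C12) bonds (24 ⇒ 22).** Both heterocycles are cut at once, back to the open diketone 22, in which the C4 oxygen and the C12 carboxyl are still masked. Forming either ring earlier would carry an acid-labile enol ether or a base-labile dienyl lactone through the whole sequence. Forward, acid must free the C12 acid and the C4 hydroxyl; each adds to the ketone five atoms away, and two molecules of water are lost (through seco acid 23). C10 is quaternary, so the C1 lactol can dehydrate only toward C2, and the ring fixes the C5=C6 geometry.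

**C1=C6 (22 ⇒ 20, the key cut).** Reconnecting the two ketone carbons of 22 turns the ten-membered ring into octalin 20. This is preferred to any cut of a single ring bond, because a cleavage in the forward direction forms the medium ring without an entropic penalty. A cycloaddition route to ring A was set aside: the two termini of the diene it would need differ only through remote substituents, so the position of C4 relative to C7 and C10 would be left to chance. Precursor 20 is an ordinary fused bicycle with three stereocentres. The forward reaction must cleave the tetra-alkyl C1=C6 bond in the presence of the ester-bearing C7=C11 bond (through ozonide 21).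

**C10–CH3 bond and protecting groups (20 ⇒ 19 ⇒ 18 ⇒ 17 ⇒ 16).** Silylation, acetylation and selective desilylation lead back to tertiary alcohol 17, and removal of the C10 methyl gives ring B ketone 16. Adding the methyl group last lets C8, already in the ring, set C10. Forward, a non-basic methyl nucleophile must attack the ketone face opposite the C8 silyloxy group, without enolising toward C9 and without touching the ester.

**C6–C7 and C11–C12 bonds (16 ⇒ 15).** Ring B and the tetrasubstituted dienoate are cut together, back to alkynyl enol triflate 15. The neighbouring cut, olefination of a C7 ketone with a substituted phosphonoacetate, would have to form a tetrasubstituted alkene at a doubly flanked ketone with no control of geometry. A syn carbopalladation of C7≡C11 from C6, followed by carbonylation, fixes the geometry mechanistically: C12 ends cis to C6. Precursor 15 is monocyclic with an open chain.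

**C1–C10 bond and the C6–O triflate (15 ⇒ 14 ⇒ 13 ⇒ 4 + 12).** The triflate comes from 1,3-diketone 14. The diketone comes by oxidation of aldol adduct 13, and 13 from ketone 4 and aldehyde 12. Placing the ring A carbonyl at C6, meta to C4, settles the constitution: the less hindered α-carbon is C1, so C4 ends para to C1 and meta to C6 as required. The forward steps ask for regioselective enolisation of 4 away from the quaternary carbon and for O-triflation on the ring oxygen of 14.

**C8–C9 bond (12 ⇒ 11 ⇒ 10 ⇒ 7 + 8; 7 ⇒ 6 ⇒ 5).** Aldehyde 12 is a protected acetate-aldol product. Cutting C8–C9 gives ynal 7 and ketene acetal 8, joined by a catalytic asymmetric aldol addition (through silyl ether 9). This is preferred to an alkynylation of a β-oxo aldehyde, which would be unstable. Ynal 7 comes from but-2-yne-1,4-diol 5 via 6. C8 is thus set by a catalyst, independently of C4.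

**C4–O bond (4 ⇒ 3 ⇒ 2 ⇒ 1).** The tertiary carbinol of ring A is cut to boronate 2 and then to 3-methylcyclohex-2-en-1-one 1. An asymmetric conjugate borylation followed by oxidation with retention installs C4 in two steps from a cheap enone. It is chosen over resolution or over addition of a methyl group to a 1,3-dione derivative, which would have no stereocontrol.

## Roads not taken

**Alternative 1:** The cut is the enol-ether bond C1=C2, with the macrocycle left for later. Ester A1 already contains C4–O–C1 as a tertiary ester of the C10 α-silyloxy acid with a homoallylic alcohol. A reduced titanium ethylidene reagent (TiCl4, TMEDA, Zn, PbCl2, CH3CHBr2) would olefinate the ester carbonyl and close the ring onto the terminal alkene to give dihydrofuran A2.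
- Merits: the dihydrofuran is made without acid; there is no question of which hydroxyl bridges to C1; both quaternary carbinols come from small separate pieces.
- Weak points: the ester lies between two fully substituted carbons and is a poor substrate for alkylidenation; the reagent is stoichiometric in several metals; the ten-membered ring, the butenolide and C8 all remain to be made by ring closure with a labile enol ether on board.
- Comparison: this road is better than the chosen plan at securing the C4–O–C1 connectivity, which the chosen plan must protect by masking C8–OH during a late cyclodehydration. Against this the chosen plan sets a medium ring obtained without macrocyclisation and both heterocycles latent in one intermediate.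

**Alternative 2:** The cut is C4–C5. CrCl2 with catalytic NiCl2 would convert iodoylidene butenolide A3 into an alkenylchromium species that adds to the tethered C4 methyl ketone, giving macrocyclic alcohol A4 with retention of alkene geometry.
- Merits: convergent; the carbocycle and the C4 carbinol form in one step; the ylidene butenolide exists before ring closure, so no late enol lactonisation is needed. In this respect it is better than the chosen plan.
- Weak points: ketones are sluggish partners in this coupling and the closure is a ten-membered cyclisation; C4 is created with only the macrocycle's conformation as a control element; the C1 dithiane must be removed later beside a dienyl lactone before the dihydrofuran can be formed.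
- Comparison: the chosen plan fixes C4 at the outset by catalysis and forms the ring by cleavage. In exchange it accepts two late cyclodehydrations.

**Alternative 3:** The cut is C3–C4, by an anionic oxy-Cope shift. KH with 18-crown-6 would ionise the C1 carbinol of divinylcyclohexanol A5; the [3,3] shift breaks C1–C6 and gives cyclodecenone A6 with the C1 ketone, C5=C6 and the quaternary C4.
- Merits: like the chosen plan it is a ring expansion with no macrocyclisation, and it delivers C5=C6 and the butenolide already in place, so only the C1 ketone has to be processed afterwards. Here it is as good as or better than the chosen plan.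
- Weak points: A5 is a crowded, doubly quaternary cyclohexanol fused to a butenolide and is long to assemble; the lactone and the silyl ethers must survive a naked alkoxide; C4 depends on the chair or boat preference of the transition state and on the geometry of a fully substituted enol ether.
- Comparison: the chosen plan works under neutral conditions at low temperature on a substrate whose three stereocentres are already secure. It pays for this with the need to differentiate two hydroxyls in the end game.

Key step: step 17

Remark: the facial sense of the two catalytic asymmetric steps (1 and 6) is taken from the published models for the nearest substrates; if a ligand delivers the antipode, its enantiomer is used.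

## Route

Step 1
Reactants: 1 3-methylcyclohex-2-en-1-one
Product: 2 (R)-3-methyl-3-(4,4,5,5-tetramethyl-1,3,2-dioxaborolan-2-yl)cyclohexan-1-one
Conditions: B2pin2, [Cu(MeCN)4]PF6 (5 mol %), (R,R)-2,3-bis(tert-butylmethylphosphino)quinoxaline (6 mol %), LiOtBu (10 mol %), MeOH (2 equiv), DMSO, rt
Reagents that add atoms: bis(pinacolato)diboron, CC1(C)OB(OC1(C)C)B1OC(C)(C)C(C)(C)O1
Why: Copper-catalysed asymmetric conjugate borylation of a β-substituted cyclic enone; the phosphine-ligated copper boryl adds to the β-carbon (C4) on the face left open by the ligand and MeOH protonates the enolate, which sets the quaternary C4 centre.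

Step 2
Reactants: 2 (R)-3-methyl-3-(4,4,5,5-tetramethyl-1,3,2-dioxaborolan-2-yl)cyclohexan-1-one
Product: 3 (S)-3-hydroxy-3-methylcyclohexan-1-one
Conditions: NaBO3·4H2O, THF/H2O, rt
Reagents that add atoms: sodium perborate, [Na+].[O-]OB=O
Why: Oxidation of a tertiary boronate; carbon migrates from boron to oxygen with retention, so C4 keeps its configuration, and the buffered perborate spares the β-hydroxy ketone from dehydration.

Step 3
Reactants: 3 (S)-3-hydroxy-3-methylcyclohexan-1-one
Product: 4 (S)-3-methyl-3-[(triethylsilyl)oxy]cyclohexan-1-one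
Conditions: Et3SiOTf, 2,6-lutidine, CH2Cl2, −78 °C
Reagents that add atoms: triethylsilyl trifluoromethanesulfonate, CC[Si](CC)(CC)OS(=O)(=O)C(F)(F)F
Why: Silylation of a tertiary alcohol with a silyl triflate; the low temperature avoids enol silane formation and blocks retro-aldol and elimination pathways in later steps.

Step 4
Reactants: 5 but-2-yne-1,4-diol
Product: 6 4-[(tert-butyldimethylsilyl)oxy]but-2-yn-1-ol
Conditions: NaH (1 equiv), THF, 0 °C; then tBuMe2SiCl, rt
Reagents that add atoms: tert-butyldimethylsilyl chloride, CC(C)(C)[Si](C)(C)Cl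
Why: Monosilylation of a symmetrical diol through its sparingly soluble monosodium alkoxide, which reacts once and leaves the second hydroxyl free.

Step 5
Reactants: 6 4-[(tert-butyldimethylsilyl)oxy]but-2-yn-1-ol
Product: 7 4-[(tert-butyldimethylsilyl)oxy]but-2-ynal
Conditions: MnO2, CH2Cl2, rt
Reagents that add atoms: none
Why: Oxidation of a propargylic alcohol with activated MnO2 stops at the ynal and does not affect the silyl ether.

Step 6
Reactants: 7 4-[(tert-butyldimethylsilyl)oxy]but-2-ynal; 8 1-methoxy-1-[(trimethylsilyl)oxy]ethene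
Product: 10 methyl (S)-6-[(tert-butyldimethylsilyl)oxy]-3-hydroxyhex-4-ynoate, via trimethylsilyl ether 9 (not isolated)
Conditions: Ti(OiPr)4 (2 mol %), (S)-2-[(3-bromo-5-tert-butyl-2-hydroxybenzylidene)amino]-2′-hydroxy-1,1′-binaphthyl (2 mol %), 3,5-di-tert-butylsalicylic acid (2 mol %), Et2O, −10 °C; then K2CO3 (cat.), MeOH, 0 °C
Reagents that add atoms: none
Why: Catalytic enantioselective Mukaiyama aldol addition of an acetate silyl ketene acetal to a conjugated ynal under a chiral Schiff-base complex of tetravalent titanium, a substrate class for which this reaction is highly selective; the catalyst-controlled aldehyde face sets C8, and K2CO3/MeOH removes only the trimethylsilyl group.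

Step 7
Reactants: 10 methyl (S)-6-[(tert-butyldimethylsilyl)oxy]-3-hydroxyhex-4-ynoate
Product: 11 methyl (S)-6-[(tert-butyldimethylsilyl)oxy]-3-[(tert-butyldiphenylsilyl)oxy]hex-4-ynoate
Conditions: tBuPh2SiCl, imidazole, DMF, rt
Reagents that add atoms: tert-butyldiphenylsilyl chloride, CC(C)(C)[Si](Cl)(c1ccccc1)c1ccccc1
Why: Imidazole-promoted silylation of the secondary propargylic alcohol; this silyl ether is chosen because it outlasts the acid of step 18 and keeps the C8 oxygen away from C1.

Step 8
Reactants: 11 methyl (S)-6-[(tert-butyldimethylsilyl)oxy]-3-[(tert-butyldiphenylsilyl)oxy]hex-4-ynoate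
Product: 12 (S)-6-[(tert-butyldimethylsilyl)oxy]-3-[(tert-butyldiphenylsilyl)oxy]hex-4-ynal
Conditions: iBu2AlH (1.05 equiv), CH2Cl2, −78 °C; aq. potassium sodium tartrate
Reagents that add atoms: none
Why: Partial reduction of an ester with iBu2AlH; the tetrahedral aluminium acetal is stable at −78 °C and releases the aldehyde only on work-up.

Step 9
Reactants: 4 (S)-3-methyl-3-[(triethylsilyl)oxy]cyclohexan-1-one; 12 (S)-6-[(tert-butyldimethylsilyl)oxy]-3-[(tert-butyldiphenylsilyl)oxy]hex-4-ynal
Product: 13 (5S)-2-{(3S)-6-[(tert-butyldimethylsilyl)oxy]-3-[(tert-butyldiphenylsilyl)oxy]-1-hydroxyhex-4-yn-1-yl}-5-methyl-5-[(triethylsilyl)oxy]cyclohexan-1-one (epimers at the new centres C1 and C10)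
Conditions: LiN(iPr)2, THF, −78 °C; then 12, −78 °C; aq. NH4Cl
Reagents that add atoms: none
Why: Kinetic aldol addition; LiN(iPr)2 deprotonates 4 at C1, the α-CH2 remote from the quaternary C4 (the other α-carbon is neopentylic), and the lithium enolate adds to the aldehyde to form C1–C10; the two new centres are erased in steps 10 and 11.

Step 10
Reactants: 13 aldol adduct
Product: 14 (5S)-2-{(3S)-6-[(tert-butyldimethylsilyl)oxy]-3-[(tert-butyldiphenylsilyl)oxy]hex-4-ynoyl}-5-methyl-5-[(triethylsilyl)oxy]cyclohexan-1-one (enolised 1,3-diketone)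
Conditions: Dess–Martin periodinane, NaHCO3, CH2Cl2, 0 °C to rt
Reagents that add atoms: none
Why: Dess–Martin oxidation of a β-hydroxy ketone to the 1,3-diketone, obtained as its enol; the buffer keeps the silyl ethers intact.

Step 11
Reactants: 14 1,3-diketone
Product: 15 (5S)-2-{(3S)-6-[(tert-butyldimethylsilyl)oxy]-3-[(tert-butyldiphenylsilyl)oxy]hex-4-ynoyl}-5-methyl-5-[(triethylsilyl)oxy]cyclohex-1-en-1-yl trifluoromethanesulfonate
Conditions: NaH, THF, 0 °C; then Tf2O, −78 to 0 °C
Reagents that add atoms: trifluoromethanesulfonic anhydride, O=S(=O)(OS(=O)(=O)C(F)(F)F)C(F)(F)F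
Why: O-Sulfonylation of a 1,3-diketone enolate; 2-acylcyclohexanones are enolised toward the ring, and triflation of the sodium chelate on the ring oxygen gives the 2-acylcyclohex-1-enyl triflate with the C1=C6 bond in place and only the most acidic C1 hydrogen removed.

Step 12
Reactants: 15 alkynyl enol triflate
Product: 16 4-methoxybenzyl (E)-2-[(2S,7S)-2-[(tert-butyldiphenylsilyl)oxy]-7-methyl-4-oxo-7-[(triethylsilyl)oxy]-3,4,5,6,7,8-hexahydronaphthalen-1(2H)-ylidene]-3-[(tert-butyldimethylsilyl)oxy]propanoate (ester carbon C12 cis to C6)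
Conditions: Pd(OAc)2 (10 mol %), PPh3 (20 mol %), CO (1 atm), 4-MeOC6H4CH2OH (5 equiv), Et3N (2 equiv), DMF, 50 °C
Reagents that add atoms: carbon monoxide, [C-]#[O+]; 4-methoxybenzyl alcohol, COc1ccc(CO)cc1
Why: Cyclic carbopalladation with carbonylative esterification; zerovalent palladium inserts into C6–OTf, the alkenylpalladium adds syn across C7≡C11 in the 6-exo-dig mode (forming C6–C7 and ring B), and CO insertion with alcoholysis puts C12 on C11; because the addition is syn, C12 ends cis to C6 and C13 cis to C8.

Step 13
Reactants: 16 octalin dienone ester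
Product: 17 4-methoxybenzyl (E)-2-[(2S,4R,7S)-2-[(tert-butyldiphenylsilyl)oxy]-4-hydroxy-4,7-dimethyl-7-[(triethylsilyl)oxy]-3,4,5,6,7,8-hexahydronaphthalen-1(2H)-ylidene]-3-[(tert-butyldimethylsilyl)oxy]propanoate
Conditions: MeLi (3 equiv), CeCl3 (3 equiv), THF, −78 °C
Reagents that add atoms: methyllithium, [Li]C
Why: 1,2-Addition of a methylcerium reagent to the C10 ketone; the reagent is non-basic (no enolisation toward C9, which would expel the C8 silyloxy group) and ignores the hindered conjugated ester; it attacks the cyclohexenone face anti to the bulky C8 silyloxy group, held pseudoaxial by allylic 1,3-strain with the exocyclic alkylidene, as in additions to 5-substituted cyclohex-2-enones, so the C10 hydroxyl ends cis to the C8 oxygen.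

Step 14
Reactants: 17 tertiary alcohol
Product: 18 4-methoxybenzyl (E)-2-[(2S,4R,7S)-2-[(tert-butyldiphenylsilyl)oxy]-4-hydroxy-4,7-dimethyl-7-[(triethylsilyl)oxy]-3,4,5,6,7,8-hexahydronaphthalen-1(2H)-ylidene]-3-hydroxypropanoate
Conditions: HF·pyridine, pyridine, THF, 0 °C
Reagents that add atoms: none
Why: Buffered fluoride desilylation; the unhindered primary allylic silyl ether reacts much faster than the secondary tert-butyldiphenylsilyl and tertiary triethylsilyl ethers, and any loss at C4 is repaired in step 16.

Step 15
Reactants: 18 diol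
Product: 19 4-methoxybenzyl (E)-3-acetoxy-2-[(2S,4R,7S)-2-[(tert-butyldiphenylsilyl)oxy]-4-hydroxy-4,7-dimethyl-7-[(triethylsilyl)oxy]-3,4,5,6,7,8-hexahydronaphthalen-1(2H)-ylidene]propanoate
Conditions: Ac2O, pyridine, DMAP (cat.), CH2Cl2, 0 °C
Reagents that add atoms: acetic anhydride, CC(=O)OC(C)=O
Why: Acetylation of the primary alcohol; the tertiary C10 alcohol does not react at 0 °C.

Step 16
Reactants: 19 acetate
Product: 20 4-methoxybenzyl (E)-3-acetoxy-2-[(2S,4R,7S)-2-[(tert-butyldiphenylsilyl)oxy]-4,7-dimethyl-4,7-bis[(triethylsilyl)oxy]-3,4,5,6,7,8-hexahydronaphthalen-1(2H)-ylidene]propanoate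
Conditions: Et3SiOTf, 2,6-lutidine, CH2Cl2, −40 to 0 °C
Reagents that add atoms: triethylsilyl trifluoromethanesulfonate, CC[Si](CC)(CC)OS(=O)(=O)C(F)(F)F
Why: Silylation of the tertiary allylic alcohol with a silyl triflate under lutidine buffering, so that the key-step product is a plain diketone with no free hydroxyl to form hemiketals.

Step 17
Reactants: 20 octalin dienoate
Product: 22 4-methoxybenzyl (Z)-3-acetoxy-2-[(4S,8S,10R)-8-[(tert-butyldiphenylsilyl)oxy]-4,10-dimethyl-1,6-dioxo-4,10-bis[(triethylsilyl)oxy]cyclodecan-7-ylidene]propanoate (skeletal numbering), via secondary ozonide 21 (not isolated)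
Conditions: O3, CH2Cl2, −78 °C (Sudan Red 7B end point); then Me2S, −78 °C to rt
Reagents that add atoms: ozone, [O-][O+]=O
Why: Ozone adds as a 1,3-dipole to the tetra-alkyl C1=C6 bond; the primary ozonide fragments to a ketone and a carbonyl oxide that stay tethered and recombine to ozonide 21 (or its peroxidic equivalents), and Me2S reduces the O–O bond to release the C1 and C6 ketones. The closest known reactions are the ozonolysis of bicyclo[4.4.0]dec-1(6)-enes to cyclodecane-1,6-diones and the γ,δ-selective ozonolysis of 2,4-dienoates. The ten-membered ring arises by cleavage of the bond shared by rings A and B and not by a cyclisation, so no end-to-end closure and no high dilution are involved. No stereocentre is formed; C4, C8 and C10 are carried unchanged, and none is α to a new carbonyl with an exchangeable hydrogen (C10 is quaternary). The selectivity required is attack on C1=C6 in preference to C7=C11 and to the arene rings. It is secured by electron density: C1=C6 carries four alkyl groups and is twisted out of conjugation, whereas C7=C11 bears the ester and becomes still poorer once the C6 ketone exists, so over-oxidation is self-limiting and ozone is metered to the indicator end point. The product holds a Z 4-oxo-2-enoate (C6/C12) and a γ-silyloxy ketone (C1/C4), the latent forms of both oxygen heterocycles.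

Step 18
Reactants: 22 cyclodecane-1,6-dione
Product: 24 (4S,8S,10R)-13-acetoxy-8-[(tert-butyldiphenylsilyl)oxy]-1,4-epoxy-10-hydroxygermacra-1,5,7(11)-trien-12,6-olide, via seco keto acid 23 (not isolated)
Conditions: CF3CO2H/CH2Cl2 (1:9), anisole, 0 °C; evaporate; camphorsulfonic acid (10 mol %), 4 Å molecular sieves, benzene, 40 °C
Reagents that add atoms: none
Why: Acid unmasking followed by double cyclodehydration; CF3CO2H cleaves the 4-methoxybenzyl ester (cation trapped by anisole) and the two tertiary triethylsilyl ethers but not the C8 silyl ether or the acetate, the C12 acid adds to the C6 ketone (Z 4-oxo-2-enoic acids exist as 5-hydroxybutenolides) and the C4 hydroxyl adds to the C1 ketone (five-membered lactol); camphorsulfonic acid over sieves then removes two molecules of water, giving the C1=C2 enol ether (C10 has no hydrogen) and the C5=C6 enol lactone, whose geometry (C4 cis to C7) is imposed by the nine-membered ring that contains it.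

Step 19
Reactants: 24 silyl-protected tricycle
Product: 25 (4S,8S,10R)-13-acetoxy-1,4-epoxy-8,10-dihydroxygermacra-1,5,7(11)-trien-12,6-olide
Conditions: Bu4NF, AcOH (1:1), THF, 0 °C to rt
Reagents that add atoms: none
Why: Fluoride desilylation buffered with acetic acid, so that the dienyl lactone, the acetate and the enol ether meet neither free alkoxide nor strong acid.

Step 20
Reactants: 25 diol
Product: 26 CNP0394509.2: (4S,8S,10R)-13-acetoxy-1,4-epoxy-10-hydroxy-8-(2-methylprop-2-enoyloxy)germacra-1,5,7(11)-trien-12,6-olide
Conditions: methacrylic anhydride, Et3N, DMAP (cat.), CH2Cl2, 0 °C to rt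
Reagents that add atoms: methacrylic anhydride, CC(=C)C(=O)OC(=O)C(C)=C
Why: DMAP-catalysed acylation of the secondary C8 alcohol; the tertiary C10 alcohol is too hindered to compete.

## Compound list

1 | 3-methylcyclohex-2-en-1-one | CC1=CC(=O)CCC1 | starting material
2 | (R)-3-methyl-3-(4,4,5,5-tetramethyl-1,3,2-dioxaborolan-2-yl)cyclohexan-1-one | O=C1C[C@@](C)(B2OC(C)(C)C(C)(C)O2)CCC1 | intermediate
3 | (S)-3-hydroxy-3-methylcyclohexan-1-one | O=C1C[C@@](C)(O)CCC1 | intermediate
4 | (S)-3-methyl-3-[(triethylsilyl)oxy]cyclohexan-1-one (carbonyl carbon = C6, quaternary carbon = C4) | O=C1C[C@@](C)(O[Si](CC)(CC)CC)CCC1 | intermediate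
5 | but-2-yne-1,4-diol | OCC#CCO | starting material
6 | 4-[(tert-butyldimethylsilyl)oxy]but-2-yn-1-ol | OCC#CCO[Si](C)(C)C(C)(C)C | intermediate
7 | 4-[(tert-butyldimethylsilyl)oxy]but-2-ynal | O=CC#CCO[Si](C)(C)C(C)(C)C | intermediate
8 | 1-methoxy-1-[(trimethylsilyl)oxy]ethene | C=C(OC)O[Si](C)(C)C | starting material
9 | methyl (S)-6-[(tert-butyldimethylsilyl)oxy]-3-[(trimethylsilyl)oxy]hex-4-ynoate | COC(=O)C[C@H](O[Si](C)(C)C)C#CCO[Si](C)(C)C(C)(C)C | intermediate (not isolated)
10 | methyl (S)-6-[(tert-butyldimethylsilyl)oxy]-3-hydroxyhex-4-ynoate | COC(=O)C[C@H](O)C#CCO[Si](C)(C)C(C)(C)C | intermediate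
11 | methyl (S)-6-[(tert-butyldimethylsilyl)oxy]-3-[(tert-butyldiphenylsilyl)oxy]hex-4-ynoate | COC(=O)C[C@H](O[Si](c1ccccc1)(c1ccccc1)C(C)(C)C)C#CCO[Si](C)(C)C(C)(C)C | intermediate
12 | (S)-6-[(tert-butyldimethylsilyl)oxy]-3-[(tert-butyldiphenylsilyl)oxy]hex-4-ynal | O=CC[C@H](O[Si](c1ccccc1)(c1ccccc1)C(C)(C)C)C#CCO[Si](C)(C)C(C)(C)C | intermediate
13 | (5S)-2-{(3S)-6-[(tert-butyldimethylsilyl)oxy]-3-[(tert-butyldiphenylsilyl)oxy]-1-hydroxyhex-4-yn-1-yl}-5-methyl-5-[(triethylsilyl)oxy]cyclohexan-1-one (epimers at C1 and C10) | O=C1C[C@@](C)(O[Si](CC)(CC)CC)CCC1C(O)C[C@H](O[Si](c1ccccc1)(c1ccccc1)C(C)(C)C)C#CCO[Si](C)(C)C(C)(C)C | intermediate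
14 | (5S)-2-{(3S)-6-[(tert-butyldimethylsilyl)oxy]-3-[(tert-butyldiphenylsilyl)oxy]hex-4-ynoyl}-5-methyl-5-[(triethylsilyl)oxy]cyclohexan-1-one (enolised) | O=C1C[C@@](C)(O[Si](CC)(CC)CC)CCC1C(=O)C[C@H](O[Si](c1ccccc1)(c1ccccc1)C(C)(C)C)C#CCO[Si](C)(C)C(C)(C)C | intermediate
15 | (5S)-2-{(3S)-6-[(tert-butyldimethylsilyl)oxy]-3-[(tert-butyldiphenylsilyl)oxy]hex-4-ynoyl}-5-methyl-5-[(triethylsilyl)oxy]cyclohex-1-en-1-yl trifluoromethanesulfonate | O=C(C[C@H](O[Si](c1ccccc1)(c1ccccc1)C(C)(C)C)C#CCO[Si](C)(C)C(C)(C)C)C1=C(OS(=O)(=O)C(F)(F)F)C[C@@](C)(O[Si](CC)(CC)CC)CC1 | intermediate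
16 | 4-methoxybenzyl (E)-2-[(2S,7S)-2-[(tert-butyldiphenylsilyl)oxy]-7-methyl-4-oxo-7-[(triethylsilyl)oxy]-3,4,5,6,7,8-hexahydronaphthalen-1(2H)-ylidene]-3-[(tert-butyldimethylsilyl)oxy]propanoate | CC(C)(C)[Si](c1ccccc1)(c1ccccc1)O[C@H]1CC(=O)C2=C(C[C@@](C)(O[Si](CC)(CC)CC)CC2)/C1=C(/CO[Si](C)(C)C(C)(C)C)C(=O)OCc1ccc(OC)cc1 | intermediate
17 | 4-methoxybenzyl (E)-2-[(2S,4R,7S)-2-[(tert-butyldiphenylsilyl)oxy]-4-hydroxy-4,7-dimethyl-7-[(triethylsilyl)oxy]-3,4,5,6,7,8-hexahydronaphthalen-1(2H)-ylidene]-3-[(tert-butyldimethylsilyl)oxy]propanoate | CC(C)(C)[Si](c1ccccc1)(c1ccccc1)O[C@H]1C[C@@](C)(O)C2=C(C[C@@](C)(O[Si](CC)(CC)CC)CC2)/C1=C(/CO[Si](C)(C)C(C)(C)C)C(=O)OCc1ccc(OC)cc1 | intermediate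
18 | 4-methoxybenzyl (E)-2-[(2S,4R,7S)-2-[(tert-butyldiphenylsilyl)oxy]-4-hydroxy-4,7-dimethyl-7-[(triethylsilyl)oxy]-3,4,5,6,7,8-hexahydronaphthalen-1(2H)-ylidene]-3-hydroxypropanoate | CC(C)(C)[Si](c1ccccc1)(c1ccccc1)O[C@H]1C[C@@](C)(O)C2=C(C[C@@](C)(O[Si](CC)(CC)CC)CC2)/C1=C(/CO)C(=O)OCc1ccc(OC)cc1 | intermediate
19 | 4-methoxybenzyl (E)-3-acetoxy-2-[(2S,4R,7S)-2-[(tert-butyldiphenylsilyl)oxy]-4-hydroxy-4,7-dimethyl-7-[(triethylsilyl)oxy]-3,4,5,6,7,8-hexahydronaphthalen-1(2H)-ylidene]propanoate | CC(C)(C)[Si](c1ccccc1)(c1ccccc1)O[C@H]1C[C@@](C)(O)C2=C(C[C@@](C)(O[Si](CC)(CC)CC)CC2)/C1=C(/COC(C)=O)C(=O)OCc1ccc(OC)cc1 | intermediate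
20 | 4-methoxybenzyl (E)-3-acetoxy-2-[(2S,4R,7S)-2-[(tert-butyldiphenylsilyl)oxy]-4,7-dimethyl-4,7-bis[(triethylsilyl)oxy]-3,4,5,6,7,8-hexahydronaphthalen-1(2H)-ylidene]propanoate (key-step precursor) | CC(C)(C)[Si](c1ccccc1)(c1ccccc1)O[C@H]1C[C@@](C)(O[Si](CC)(CC)CC)C2=C(C[C@@](C)(O[Si](CC)(CC)CC)CC2)/C1=C(/COC(C)=O)C(=O)OCc1ccc(OC)cc1 | intermediate
21 | secondary ozonide of 20 (1,2,4-trioxolane spanning C1 and C6; mixture at the two ketal carbons) | CC(C)(C)[Si](c1ccccc1)(c1ccccc1)O[C@H]1C[C@@](C)(O[Si](CC)(CC)CC)C23CC[C@](C)(O[Si](CC)(CC)CC)CC(OO2)(O3)/C1=C(/COC(C)=O)C(=O)OCc1ccc(OC)cc1 | intermediate (not isolated)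
22 | 4-methoxybenzyl (Z)-3-acetoxy-2-[(4S,8S,10R)-8-[(tert-butyldiphenylsilyl)oxy]-4,10-dimethyl-1,6-dioxo-4,10-bis[(triethylsilyl)oxy]cyclodecan-7-ylidene]propanoate (skeletal numbering; key-step product) | CC(C)(C)[Si](c1ccccc1)(c1ccccc1)O[C@H]1C[C@@](C)(O[Si](CC)(CC)CC)C(=O)CC[C@](C)(O[Si](CC)(CC)CC)CC(=O)/C1=C(/COC(C)=O)C(=O)OCc1ccc(OC)cc1 | intermediate
23 | (Z)-3-acetoxy-2-[(4S,8S,10R)-8-[(tert-butyldiphenylsilyl)oxy]-4,10-dihydroxy-4,10-dimethyl-1,6-dioxocyclodecan-7-ylidene]propanoic acid (drawn open; present as C1 lactol and C6 hydroxybutenolide) | CC(C)(C)[Si](c1ccccc1)(c1ccccc1)O[C@H]1C[C@@](C)(O)C(=O)CC[C@](C)(O)CC(=O)/C1=C(/COC(C)=O)C(=O)O | intermediate (not isolated)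
24 | (4S,8S,10R)-13-acetoxy-8-[(tert-butyldiphenylsilyl)oxy]-1,4-epoxy-10-hydroxygermacra-1,5,7(11)-trien-12,6-olide | CC(C)(C)[Si](c1ccccc1)(c1ccccc1)O[C@H]1C[C@@](C)(O)C2=CC[C@@](C)(/C=C3/OC(=O)C(COC(C)=O)=C31)O2 | intermediate
25 | (4S,8S,10R)-13-acetoxy-1,4-epoxy-8,10-dihydroxygermacra-1,5,7(11)-trien-12,6-olide | O[C@H]1C[C@@](C)(O)C2=CC[C@@](C)(/C=C3/OC(=O)C(COC(C)=O)=C31)O2 | intermediate
26 | CNP0394509.2: (4S,8S,10R)-13-acetoxy-1,4-epoxy-10-hydroxy-8-(2-methylprop-2-enoyloxy)germacra-1,5,7(11)-trien-12,6-olide | C=C(C)C(=O)O[C@H]1C[C@@](C)(O)C2=CC[C@@](C)(/C=C3/OC(=O)C(COC(C)=O)=C31)O2 | target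

## Step count and uncertain steps

Total: 20 steps. Longest linear sequence: 17 steps (5 → 12, then steps 9–20); the branch from 1 is 15 steps.

**Step 17 (key step).**
- What may go wrong: incomplete discrimination between C1=C6 and the C7=C11 bond or the anisyl ring; epoxidation instead of cleavage at the hindered tetrasubstituted alkene; sluggish reduction of the hindered peroxide; transannular aldol condensation of the 1,6-dione during work-up.
- Fallback: from 20, stoichiometric OsO4 in pyridine/THF followed by NaHSO3 dihydroxylates the more electron-rich C1=C6 bond to cis-1,6-diol F1. Pb(OAc)4 with K2CO3 in benzene then cleaves the glycol, the classical two-stage opening of an octalin to a cyclodecanedione, and returns to 22.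

**Step 12.**
- What may go wrong: carbonylation of the alkenylpalladium before alkyne insertion; β-elimination of the C13 silyloxy group from the alkenylpalladium after insertion; base-induced loss of the C8 silyloxy group from the β-silyloxy ketone, which would lead on to aromatisation of ring B.
- Fallback: separate ring closure from carbonylation. From 15, Pd(PPh3)4, B2pin2 and KOAc in toluene effect cyclisation with borylative termination to alkenyl boronate F2. N-Iodosuccinimide in MeCN replaces boron by iodine with retention to give alkenyl iodide F3. Pd(OAc)2/PPh3, CO, 4-methoxybenzyl alcohol and Et3N at room temperature then give 16.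

**Step 11.**
- What may go wrong: triflation on the side-chain oxygen instead of the ring oxygen, or loss of the β-silyloxy group from the acyl chain under basic conditions.
- Fallback: form the triflate before the chain is attached, on the simplest 2-acyl ketone. From 4, LiN(iPr)2 then 1-acetylimidazole gives 2-acetyl diketone F4. NaH/Tf2O gives 2-acetylcyclohexenyl triflate F5, and any regioisomer is removed at this cheap stage. A boron aldol addition of the methyl ketone (chlorodiisopinocampheylborane, Et3N) to ynal 7 gives β-hydroxy ketone F6 with reagent control at C8, and tBuPh2SiCl/imidazole returns to 15.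

**Step 18.**
- What may go wrong: elimination or ionisation of the tertiary C4 and C10 alcohols; α-ketol shift at C10–C1; transannular aldol reaction between C2 or C5 and the opposite carbonyl; incomplete dehydration of the lactol or of the hydroxybutenolide in protic acid.
- Fallback: make the two eliminations non-protic. From 22, CF3CO2H/anisole as above gives 23. PPTS and HC(OMe)3 in MeOH convert the lactol and the hydroxybutenolide into bis(methyl ketal) F7. Me3SiOTf with iPr2NEt in CH2Cl2 at −20 °C then removes methanol from both ketal carbons (ketal-to-enol-ether elimination; the C10 hydroxyl is silylated in passing and freed with K2CO3/MeOH), returning to 24.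

## Further compounds

F1 | step 17 | cis-1,6-diol of 20 (hydroxyls at C1 and C6; face not specified) | CC(C)(C)[Si](c1ccccc1)(c1ccccc1)O[C@H]1C[C@@](C)(O[Si](CC)(CC)CC)C2(O)CC[C@](C)(O[Si](CC)(CC)CC)CC2(O)/C1=C(/COC(C)=O)C(=O)OCc1ccc(OC)cc1
F2 | step 12 | alkenyl pinacol boronate (boron on C11 cis to C6; otherwise as 16) | CC(C)(C)[Si](c1ccccc1)(c1ccccc1)O[C@H]1CC(=O)C2=C(C[C@@](C)(O[Si](CC)(CC)CC)CC2)/C1=C(/CO[Si](C)(C)C(C)(C)C)B1OC(C)(C)C(C)(C)O1
F3 | step 12 | alkenyl iodide (iodine on C11 cis to C6; otherwise as 16) | CC(C)(C)[Si](c1ccccc1)(c1ccccc1)O[C@H]1CC(=O)C2=C(C[C@@](C)(O[Si](CC)(CC)CC)CC2)/C1=C(/CO[Si](C)(C)C(C)(C)C)I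
F4 | step 11 | (5S)-2-acetyl-5-methyl-5-[(triethylsilyl)oxy]cyclohexan-1-one | CC(=O)C1CC[C@](C)(O[Si](CC)(CC)CC)CC1=O
F5 | step 11 | (5S)-2-acetyl-5-methyl-5-[(triethylsilyl)oxy]cyclohex-1-en-1-yl trifluoromethanesulfonate | CC(=O)C1=C(OS(=O)(=O)C(F)(F)F)C[C@@](C)(O[Si](CC)(CC)CC)CC1
F6 | step 11 | (5S)-2-{(3S)-6-[(tert-butyldimethylsilyl)oxy]-3-hydroxyhex-4-ynoyl}-5-methyl-5-[(triethylsilyl)oxy]cyclohex-1-en-1-yl trifluoromethanesulfonate | O=C(C[C@H](O)C#CCO[Si](C)(C)C(C)(C)C)C1=C(OS(=O)(=O)C(F)(F)F)C[C@@](C)(O[Si](CC)(CC)CC)CC1
F7 | step 18 | bis(methyl ketal): C1 methyl ketal of the 1,4-epoxide and C6 methoxybutenolide (C1 and C6 configuration not specified) | CC(C)(C)[Si](c1ccccc1)(c1ccccc1)O[C@H]1C[C@@](C)(O)C2(OC)CC[C@@](C)(CC3(OC)OC(=O)C(COC(C)=O)=C31)O2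
A1 | alternative 1 | olefinic ester: tertiary homoallylic C4 ester of the C10 α-silyloxy acid | COc1ccc(COCC[C@@](C)(O[Si](CC)(CC)CC)C(=O)O[C@@](C)(CC=C)CO[Si](C(C)C)(C(C)C)C(C)C)cc1
A2 | alternative 1 | dihydrofuran with both quaternary centres | COc1ccc(COCC[C@@](C)(O[Si](CC)(CC)CC)C2=CC[C@@](C)(CO[Si](C(C)C)(C(C)C)C(C)C)O2)cc1
A3 | alternative 2 | E iodoylidene butenolide with tethered C4 methyl ketone and C1 dithiane | I/C=C1/OC(=O)C(CO[Si](C)(C)C(C)(C)C)=C1[C@@H](O[Si](C)(C)C(C)(C)C)C[C@@](C)(O[Si](CC)(CC)CC)C1(SCCCS1)CCC(C)=O
A4 | alternative 2 | macrocyclic tertiary alcohol | CC(C)(C)[Si](C)(C)O[C@H]1C[C@@](C)(O[Si](CC)(CC)CC)C2(SCCCS2)CC[C@](C)(O)/C=C3/OC(=O)C(CO[Si](C)(C)C(C)(C)C)=C31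
A5 | alternative 3 | cis-1-vinyl-2-alkenylcyclohexanol fused to the butenolide (C1 and C6 configuration and enol-ether geometry not encoded) | C=CC1(O)C2(C=C(C)O[Si](CC)(CC)CC)OC(=O)C(CO[Si](C)(C)C(C)(C)C)=C2[C@@H](O[Si](C)(C)C(C)(C)C)C[C@@]1(C)OCOC
A6 | alternative 3 | cyclodecenone with C1 ketone and ylidene butenolide | CC(C)(C)[Si](C)(C)O[C@H]1C[C@@](C)(OCOC)C(=O)CC[C@](C)(O[Si](CC)(CC)CC)/C=C2/OC(=O)C(CO[Si](C)(C)C(C)(C)C)=C21
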